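## The problem

The target **16** is an achiral, fully substituted 2-aminoimidazole (ring A). N1 carries a methyl group, C4 a 4-methoxybenzyl group and C5 a 3-hydroxy-4,5-dimethoxybenzyl group. The exocyclic nitrogen on C2 is bonded to C4 of a 1-methylimidazole-2,5-dione (ring B). There is no stereocentre to set, so the difficulty is regiochemical: two similar benzyl arms must sit on C4 and C5 in a fixed relation to the N1-methyl group. A ring synthesis from a near-symmetrical precursor or a late N-methylation would not guarantee that relation. Ring B is an N-acylamidine in a hydantoin-like ring; it opens under hydroxide or strong nucleophiles and should be attached late. The phenol and the 2-amino group are acidic, nucleophilic sites that must be masked while strong base, a sulfonylating agent and an organozinc reagent are in use. The only stereochemical elements on the route are transient: an alkene geometry and one racemic sp3 carbon, both erased before the key step. The enabling feature is that N1(CH3)–C2(NH2)=N3–C4(=O)–C5H2 of ring A is creatinine (**1**). Its C5 methylene is aldol-active and can take up the C5 arm. Its C4 carbonyl, once enolised towards C5, becomes the oxygen of an aromatic 4-hydroxyimidazole, whose triflate presents C4 for a benzyl–metal coupling.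

## Retrosynthesis

**Phenol unmasking (16 ⇐ 15).** The O–Si bond of the triisopropylsilyl ether **15** is cut last. A bulky aryl silyl ether is chosen because it should survive hydrogenation, an amide base, an organozinc reagent and buffered hydrazine. A benzyl ether would be lost in the alkene hydrogenation. The forward step only needs a non-basic fluoride source so that ring B stays closed.

**Ring B attachment (15 ⇐ 12 + 13).** The exocyclic N–C4 bond of ring B is cut, giving the free 2-aminoimidazole **12** and 1-methylparabanic acid (**13**). This is preferred to cutting the C2–N bond of ring A because it uses the amine that the creatinine skeleton already carries and brings ring B in as a bought, intact unit. The forward reaction is an addition–elimination at the C4 carbonyl of **13**, activated in the flask as the O-silyl imidate **14**. It must select that carbonyl over C5 and C2.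

**Amine unmasking (12 ⇐ 11).** The N,N-dimethylformamidine of **11** is cut back to NH2. The formamidine goes on in one step, leaves no N–H on the molecule and is inert to amide bases and organozinc reagents, which carbamates on this ambident guanidine would not match as simply. The forward step must remove it without touching the aryl silyl ether.

**Key disconnection (11 ⇐ 8 + 10).** The C4–CH2 bond to the 4-methoxybenzyl arm is cut, giving the imidazol-4-yl triflate **8** and 4-methoxybenzylzinc chloride (**10**). The neighbouring cut at C5–CH2 is kept for the aldol, because C5 is the nucleophilic carbon of creatinine and C4 its electrophilic, oxygen-bearing carbon. Direct addition of a benzyl nucleophile to the C4 carbonyl is not an option, since deprotonation at C5 to the aromatic enolate would outrun it. The precursor **8** lacks a whole aryl arm and is an aromatic ring with a single C–O electrophile. The forward reaction must achieve oxidative addition into an electron-rich, ortho-substituted heteroaryl triflate.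

**Zinc reagent (10 ⇐ 9).** The C–Zn bond is traced to 4-methoxybenzyl chloride (**9**) by direct zinc insertion. The forward step must keep Wurtz dimerisation low.

**Aromatisation by O-sulfonylation (8 ⇐ 6 via 7).** The O–S bond is cut to the 5-benzylimidazol-4-one **6**. Deprotonation of C5–H gives the aromatic potassium 4-oxidoimidazole **7**. The forward step must place the sulfonyl group on oxygen; the racemic C5 centre vanishes here.

**Amidine installation (6 ⇐ 5).** The formamidine carbon is removed to give the 5-benzylcreatinine **5**. Its exocyclic NH2 is the only N–H, and C5 is a methine that cannot form an enaminone.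

**Saturation, silylation and aldol (5 ⇐ 4 ⇐ 3 ⇐ 1 + 2).** The C5–CH2 arm is traced through hydrogenation of the arylidene **4**, silylation of the phenol **3**, and cleavage of the exocyclic C5=CH bond to creatinine (**1**) and 3-hydroxy-4,5-dimethoxybenzaldehyde (**2**). The aldol cut removes the whole oxygenated aryl arm and leaves two bought materials. The condensation is done before silylation so that the acetate-buffered hot medium never meets the silyl ether.

## Roads not taken

Alternative 1: Ring A would be built and the C4 arm completed in one step. The cut removes the N3–C4 bond and the CH–aryl bond of the 4-methoxybenzyl group, leading to the racemic N-tosyl N-propargylguanidine A1 and 4-methoxyphenyl triflate A2. In the forward step Pd(OAc)2, RuPhos and LiOtBu would generate an arylpalladium species that activates the terminal alkyne. The guanidine nitrogen would add 5-exo-dig, reductive elimination would form the CH–aryl bond, and a proton shift would give the N-tosyl 2-aminoimidazole A3. Its merits are real: a ring and a C–C bond arise together from an acyclic precursor, and this reaction type is established for N-propargylguanidines, so its precedent is closer than that for triflate **8**. The weak points are these: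
- A1 needs a multi-step preparation from an enolisable arylacetaldehyde.
- The exocyclic alkene must isomerise cleanly into the ring.
- The sulfonyl group must later be removed reductively in the presence of three aryl ethers, and a benzyl ether must still be cleaved.

Against its better key-step precedent the chosen plan sets a ring bought complete as creatinine, regiochemistry that is never in question, and protecting groups that come off under mild, non-reductive conditions.

Alternative 2: The C5–CH2 bond would be formed last. The cut gives the bis-Boc-protected 5-iodoimidazole A4 and the N-hydroxyphthalimide ester A5 of the benzyloxy-dimethoxyphenylacetic acid. In an undivided cell with a zinc anode, NiCl2(dme) and 4,4'-di-tert-butyl-2,2'-bipyridine would couple them with loss of CO2 to give the dibenzylated imidazole A6. In one respect this is better than the chosen plan: a C–I bond at the electron-rich ring adds to low-valent nickel far more readily than a C–O bond adds to palladium, and no organometallic reagent has to be prepared. Its weaknesses for this target are these: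
- A4 presupposes a 4-benzyl-1-methyl-2-aminoimidazole with the methyl group already correctly placed, so the regiochemical problem is moved and not solved.
- The electron-rich iodide is prone to reductive deiodination at the cathode.
- Benzylic radicals dimerise readily.
- The arylacetic acid must first be homologated from **2**.

The chosen plan answers with the aldol condensation of creatinine, a one-step, reagent-free way of attaching the same C5 arm.

Alternative 3: Ring B would arrive complete. The cut is the C2–N bond of ring A, giving the 2-bromo-4,5-dibenzylimidazole A7 and 4-amino-1-methylimidazole-2,5-dione A8. Zerovalent palladium from Pd2(dba)3 and tBuBrettPhos with K3PO4 would join them to the O-benzyl ether A9 of the target, and hydrogenolysis would finish. This is the most convergent of the four plans. It leaves one step after the key step where the chosen plan has three, and it never handles a free 2-aminoimidazole. Its weak points are these: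
- A8 is a poorly nucleophilic, ambident amidine (exocyclic nitrogen against ring nitrogen) and is base-labile at amination temperatures.
- The 2-bromide is flanked by the N-methyl group, and the product can chelate palladium.
- A7 still requires a regiocontrolled synthesis of the whole 4,5-dibenzyl-1-methylimidazole.

The chosen plan has a longer end game, but its ring B attachment is the established condensation for this amine class, and its regiochemistry is fixed from the first step.

Key step: step 7

Assumption: the condensation product is written as the E isomer (aryl group syn to the C4 carbonyl, away from the N1-methyl group), the isomer expected to be favoured for an N1-methylated 5-arylidene imidazolone. The Z isomer, if formed, would be hydrogenated to the same compound.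

## Route

Step 1
Reactants: 1 creatinine (2-amino-1-methyl-1,5-dihydro-4H-imidazol-4-one); 2 3-hydroxy-4,5-dimethoxybenzaldehyde
Product: 3 (E)-2-amino-5-(3-hydroxy-4,5-dimethoxybenzylidene)-1-methyl-1,5-dihydro-4H-imidazol-4-one
Conditions: NaOAc, AcOH, 118 °C
Reagents that add atoms: none
Why: Knoevenagel-type aldol condensation; the C5 methylene of creatinine, flanked by the C4 carbonyl and N1, condenses readily with aryl aldehydes under acetate buffering, and the free phenol is inert in this medium. The alkene geometry is of no consequence because the double bond is saturated in step 3.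

Step 2
Reactants: 3 (E)-2-amino-5-(3-hydroxy-4,5-dimethoxybenzylidene)-1-methyl-1,5-dihydro-4H-imidazol-4-one
Product: 4 (E)-2-amino-5-[4,5-dimethoxy-3-(triisopropylsilyloxy)benzylidene]-1-methyl-1,5-dihydro-4H-imidazol-4-one
Conditions: iPr3SiCl, imidazole, DMF, 25 °C
Reagents that add atoms: triisopropylsilyl chloride, CC(C)[Si](Cl)(C(C)C)C(C)C
Why: Imidazole-promoted O-silylation of a phenol; only the phenolic oxygen forms a hydrolytically stable bond to silicon, and any N-silylation of the amidine unit is reversed on aqueous work-up. The silyl ether also makes the polar arylidene soluble for the next steps.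

Step 3
Reactants: 4 (E)-2-amino-5-[4,5-dimethoxy-3-(triisopropylsilyloxy)benzylidene]-1-methyl-1,5-dihydro-4H-imidazol-4-one
Product: 5 racemic 2-amino-5-[4,5-dimethoxy-3-(triisopropylsilyloxy)benzyl]-1-methyl-1,5-dihydro-4H-imidazol-4-one
Conditions: H2 (1 atm), 10% Pd/C, MeOH–EtOAc, 25 °C
Reagents that add atoms: none
Why: Heterogeneous catalytic hydrogenation of a conjugated arylidene C=C bond, a classical reduction of 5-arylidene creatinines. The new C5 stereocentre forms as a racemate and is erased by enolisation in step 5; the aryl silyl ether and the anisole-type rings are not affected.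

Step 4
Reactants: 5 racemic 2-amino-5-[4,5-dimethoxy-3-(triisopropylsilyloxy)benzyl]-1-methyl-1,5-dihydro-4H-imidazol-4-one
Product: 6 racemic (E)-N'-{5-[4,5-dimethoxy-3-(triisopropylsilyloxy)benzyl]-1-methyl-4-oxo-4,5-dihydro-1H-imidazol-2-yl}-N,N-dimethylformimidamide
Conditions: Me2NCH(OMe)2, toluene, 70 °C
Reagents that add atoms: N,N-dimethylformamide dimethyl acetal, COC(OC)N(C)C
Why: Amidine formation by condensation of a primary amino group with an amide acetal; the exocyclic NH2 carries the only N–H bonds, and C5 is a methine that cannot give an enaminone. The product has no N–H left, so the only acidic hydrogen in step 5 is C5–H.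

Step 5
Reactants: 6 racemic (E)-N'-{5-[4,5-dimethoxy-3-(triisopropylsilyloxy)benzyl]-1-methyl-4-oxo-4,5-dihydro-1H-imidazol-2-yl}-N,N-dimethylformimidamide
Product: 8 2-[(E)-(dimethylaminomethylene)amino]-5-[4,5-dimethoxy-3-(triisopropylsilyloxy)benzyl]-1-methyl-1H-imidazol-4-yl trifluoromethanesulfonate, via potassium 4-oxidoimidazole 7 (not isolated)
Conditions: KN(SiMe3)2, THF, −78 °C (degassed); then PhNTf2, −78 → 0 °C
Reagents that add atoms: N-phenylbis(trifluoromethanesulfonimide), O=S(=O)(N(c1ccccc1)S(=O)(=O)C(F)(F)F)C(F)(F)F
Why: Enolate O-sulfonylation (enol triflate formation), as practised on azol-4(5H)-ones to give azol-4-yl triflates; deprotonation at C5 is driven by aromatisation to the 4-oxidoimidazole 7, whose hard oxygen is sulfonylated by the hard triflyl donor. The racemic C5 centre disappears here, and exclusion of air guards the electron-rich enolate against oxidation at C5.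

Step 6
Reactants: 9 4-methoxybenzyl chloride
Product: 10 4-methoxybenzylzinc chloride (THF solution with LiCl, titrated and used directly)
Conditions: Zn dust (BrCH2CH2Br, Me3SiCl activation), LiCl, THF, 25 °C
Reagents that add atoms: zinc, [Zn]
Why: Direct oxidative insertion of zinc into a benzylic C–Cl bond promoted by LiCl; LiCl solubilises the organozinc as it forms and keeps the surface clean, so that insertion at room temperature outruns Wurtz dimerisation.

Step 7
Reactants: 8 2-[(E)-(dimethylaminomethylene)amino]-5-[4,5-dimethoxy-3-(triisopropylsilyloxy)benzyl]-1-methyl-1H-imidazol-4-yl trifluoromethanesulfonate; 10 4-methoxybenzylzinc chloride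
Product: 11 (E)-N'-{5-[4,5-dimethoxy-3-(triisopropylsilyloxy)benzyl]-4-(4-methoxybenzyl)-1-methyl-1H-imidazol-2-yl}-N,N-dimethylformimidamide
Conditions: Pd(OAc)2 (cat.), SPhos (cat.), THF, 25 → 50 °C
Reagents that add atoms: none
Why: Negishi cross-coupling of a heteroaryl triflate with a benzylic zinc chloride, the closest established class being azol-4-yl triflates made from azol-4(5H)-ones. The organozinc reduces Pd(OAc)2 to zerovalent palladium, which as its SPhos complex inserts into the C4–O bond of 8; the benzyl group then passes from zinc to divalent palladium, and reductive elimination forms the C4–CH2 bond and returns zerovalent palladium. No ring is closed and no stereocentre is formed. The step needs chemoselectivity for C–O insertion over attack at sulfur, which would return 6 after work-up, and over homocoupling of 10. The bulky, electron-rich biarylphosphine speeds both insertion into the electron-rich triflate and the final reductive elimination, and C4 lies next to the pyridine-type N3, which should help insertion. The substrate contributes by carrying no N–H or O–H bond (formamidine, N1-methyl, silyl ether), so the zinc reagent is not protonated and no ring anion forms that would deactivate the triflate. The transferring benzyl carbon has no β-hydrogen, so β-hydride elimination cannot intervene, and with a single C–O electrophile present regiochemistry is not an issue.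

Step 8
Reactants: 11 (E)-N'-{5-[4,5-dimethoxy-3-(triisopropylsilyloxy)benzyl]-4-(4-methoxybenzyl)-1-methyl-1H-imidazol-2-yl}-N,N-dimethylformimidamide
Product: 12 2-amino-5-[4,5-dimethoxy-3-(triisopropylsilyloxy)benzyl]-4-(4-methoxybenzyl)-1-methyl-1H-imidazole
Conditions: N2H4·H2O, AcOH, EtOH, 50 °C
Reagents that add atoms: none
Why: Transamidination (hydrazinolysis of an N,N-dimethylformamidine); hydrazine adds to the amidine carbon and the weakly basic 2-aminoimidazole is expelled. Buffering with acetic acid keeps the medium from becoming basic enough to cleave the hindered aryl silyl ether.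

Step 9
Reactants: 12 2-amino-5-[4,5-dimethoxy-3-(triisopropylsilyloxy)benzyl]-4-(4-methoxybenzyl)-1-methyl-1H-imidazole; 13 1-methylparabanic acid (1-methylimidazolidine-2,4,5-trione)
Product: 15 4-({5-[4,5-dimethoxy-3-(triisopropylsilyloxy)benzyl]-4-(4-methoxybenzyl)-1-methyl-1H-imidazol-2-yl}amino)-1-methyl-1H-imidazole-2,5-dione, via O-silylated 1-methylparabanic acid 14 (not isolated)
Conditions: 13, N,O-bis(trimethylsilyl)acetamide (BSA), toluene, 80 °C; then 12, 110 °C; aqueous work-up
Reagents that add atoms: none
Why: Condensation of an amine with a silyl-activated imide carbonyl (addition–elimination); BSA converts the N3–H imide of 13 into the O-silyl imidate 14, whose C4 is the most electrophilic carbon, and silicon carries off the displaced oxygen as siloxane. This is the established way of attaching ring B to 2-aminoimidazoles of this class, and the product tautomerises to the conjugated amino form.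

Step 10
Reactants: 15 4-({5-[4,5-dimethoxy-3-(triisopropylsilyloxy)benzyl]-4-(4-methoxybenzyl)-1-methyl-1H-imidazol-2-yl}amino)-1-methyl-1H-imidazole-2,5-dione
Product: 16 4-{[5-(3-hydroxy-4,5-dimethoxybenzyl)-4-(4-methoxybenzyl)-1-methyl-1H-imidazol-2-yl]amino}-1-methyl-1H-imidazole-2,5-dione (target)
Conditions: HF·pyridine, pyridine, THF, 0 → 25 °C
Reagents that add atoms: none
Why: Fluoride-mediated cleavage of an aryl silyl ether; pyridine-buffered HF is non-basic and anhydrous, so the base- and hydroxide-sensitive N-acylamidine of ring B should remain closed.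

## Compound list

1 | creatinine (2-amino-1-methyl-1,5-dihydro-4H-imidazol-4-one) | CN1CC(=O)N=C1N | starting material
2 | 3-hydroxy-4,5-dimethoxybenzaldehyde | COc1cc(C=O)cc(O)c1OC | starting material
3 | (E)-2-amino-5-(3-hydroxy-4,5-dimethoxybenzylidene)-1-methyl-1,5-dihydro-4H-imidazol-4-one | CN1C(N)=NC(=O)/C1=C\c1cc(O)c(OC)c(OC)c1 | intermediate
4 | (E)-2-amino-5-[4,5-dimethoxy-3-(triisopropylsilyloxy)benzylidene]-1-methyl-1,5-dihydro-4H-imidazol-4-one | CN1C(N)=NC(=O)/C1=C\c1cc(O[Si](C(C)C)(C(C)C)C(C)C)c(OC)c(OC)c1 | intermediate
5 | racemic 2-amino-5-[4,5-dimethoxy-3-(triisopropylsilyloxy)benzyl]-1-methyl-1,5-dihydro-4H-imidazol-4-one | CN1C(N)=NC(=O)C1Cc1cc(O[Si](C(C)C)(C(C)C)C(C)C)c(OC)c(OC)c1 | intermediate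
6 | racemic (E)-N'-{5-[4,5-dimethoxy-3-(triisopropylsilyloxy)benzyl]-1-methyl-4-oxo-4,5-dihydro-1H-imidazol-2-yl}-N,N-dimethylformimidamide | CN(C)/C=N/C1=NC(=O)C(Cc2cc(O[Si](C(C)C)(C(C)C)C(C)C)c(OC)c(OC)c2)N1C | intermediate
7 | potassium 2-[(E)-(dimethylaminomethylene)amino]-5-[4,5-dimethoxy-3-(triisopropylsilyloxy)benzyl]-1-methyl-1H-imidazol-4-olate | [K+].CN(C)/C=N/c1nc([O-])c(Cc2cc(O[Si](C(C)C)(C(C)C)C(C)C)c(OC)c(OC)c2)n1C | intermediate
8 | 2-[(E)-(dimethylaminomethylene)amino]-5-[4,5-dimethoxy-3-(triisopropylsilyloxy)benzyl]-1-methyl-1H-imidazol-4-yl trifluoromethanesulfonate | CN(C)/C=N/c1nc(OS(=O)(=O)C(F)(F)F)c(Cc2cc(O[Si](C(C)C)(C(C)C)C(C)C)c(OC)c(OC)c2)n1C | intermediate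
9 | 4-methoxybenzyl chloride | COc1ccc(CCl)cc1 | starting material
10 | 4-methoxybenzylzinc chloride | COc1ccc(C[Zn]Cl)cc1 | intermediate
11 | (E)-N'-{5-[4,5-dimethoxy-3-(triisopropylsilyloxy)benzyl]-4-(4-methoxybenzyl)-1-methyl-1H-imidazol-2-yl}-N,N-dimethylformimidamide | CN(C)/C=N/c1nc(Cc2ccc(OC)cc2)c(Cc2cc(O[Si](C(C)C)(C(C)C)C(C)C)c(OC)c(OC)c2)n1C | intermediate
12 | 2-amino-5-[4,5-dimethoxy-3-(triisopropylsilyloxy)benzyl]-4-(4-methoxybenzyl)-1-methyl-1H-imidazole | COc1ccc(Cc2nc(N)n(C)c2Cc2cc(O[Si](C(C)C)(C(C)C)C(C)C)c(OC)c(OC)c2)cc1 | intermediate
13 | 1-methylparabanic acid (1-methylimidazolidine-2,4,5-trione) | CN1C(=O)NC(=O)C1=O | starting material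
14 | 1-methyl-4-(trimethylsilyloxy)-1H-imidazole-2,5-dione (O-silyl tautomer of silylated 13) | CN1C(=O)N=C(O[Si](C)(C)C)C1=O | intermediate
15 | 4-({5-[4,5-dimethoxy-3-(triisopropylsilyloxy)benzyl]-4-(4-methoxybenzyl)-1-methyl-1H-imidazol-2-yl}amino)-1-methyl-1H-imidazole-2,5-dione | COc1ccc(Cc2nc(NC3=NC(=O)N(C)C3=O)n(C)c2Cc2cc(O[Si](C(C)C)(C(C)C)C(C)C)c(OC)c(OC)c2)cc1 | intermediate
16 | 4-{[5-(3-hydroxy-4,5-dimethoxybenzyl)-4-(4-methoxybenzyl)-1-methyl-1H-imidazol-2-yl]amino}-1-methyl-1H-imidazole-2,5-dione | COc1ccc(Cc2nc(NC3=NC(=O)N(C)C3=O)n(C)c2Cc2cc(O)c(OC)c(OC)c2)cc1 | target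

## Step count and risk

Total steps: 10. Longest linear sequence: 9 (steps 1–5 and 7–10 from creatinine **1**); step 6 is a one-step side branch.

**Step 7 (key step).** The most likely failure is slow oxidative addition into the electron-rich, ortho-substituted C4–O bond. Attack of the zinc reagent or chloride at sulfur would then return the imidazolone, and benzyl–benzyl homocoupling would consume **10**. The fallback gives up the C–O electrophile and inverts the polarity of the bond formation. Setting out from **6**, bromodehydration with POBr3 (2,6-lutidine, MeCN, 80 °C) would give the 4-bromoimidazole formamidine F1. Bromine–lithium exchange with n-BuLi at −78 °C would follow; C2 and C5 are blocked, so the 4-lithio species cannot migrate. Addition to 4-methoxybenzaldehyde would give the racemic imidazol-4-yl(4-methoxyphenyl)methanol F2. Ionic deoxygenation of this doubly activated carbinol with Et3SiH and CF3CO2H would return to the route at **11**.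

**Step 5.** The triflate of so electron-rich a ring may not survive isolation, through S–O hydrolysis on silica or during work-up, and the ambident enolate may be sulfonylated in part on carbon or nitrogen. The fallback replaces the sulfonate by a phosphate and palladium by nickel. Setting out from **6**, the enolate **7** would be trapped with diphenyl chlorophosphate to give the robust imidazol-4-yl diphenyl phosphate F3. Kumada–Corriu coupling of F3 with 4-methoxybenzylmagnesium chloride under NiCl2(dppp) catalysis would return to the route at **11**.

**Step 9.** The weakly nucleophilic 2-amino group may react slowly, and attack at the C5 carbonyl of the silylated trione or opening of the trione ring may compete. The fallback builds ring B on the amine in stages. Setting out from **12**, amidine formation with ethyl 2-ethoxy-2-iminoacetate would give the amidino ester F4. N-Carbamoylation of its unsubstituted nitrogen with N-succinimidyl N-methylcarbamate would give the N-(methylcarbamoyl)amidine F5. Base-promoted 5-exo-trig closure of the urea NH(CH3) onto the ester (iPr2NEt, MeCN, 60 °C) would return to the route at **15**.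

**Step 8.** Partial loss of the aryl silyl ether to the nucleophilic amine, or arrest at the N-formyl stage, would give mixtures. The fallback drops the protecting group on purpose and shortens the end game. Setting out from **11**, KOH in MeOH–H2O at reflux would cleave both the formamidine and the silyl ether to the free aminophenol F6. Excess BSA would silylate F6 in the flask to its trimethylsilyl ether F7, which would condense with **14** as in step 9 to the O-trimethylsilyl ether of the target F8. Methanolic work-up of F8 would return to the route at **16**, bypassing **12** and **15**.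

## Further compounds

F1 | step 7 | (E)-N'-{4-bromo-5-[4,5-dimethoxy-3-(triisopropylsilyloxy)benzyl]-1-methyl-1H-imidazol-2-yl}-N,N-dimethylformimidamide | CN(C)/C=N/c1nc(Br)c(Cc2cc(O[Si](C(C)C)(C(C)C)C(C)C)c(OC)c(OC)c2)n1C
F2 | step 7 | racemic (E)-N'-{5-[4,5-dimethoxy-3-(triisopropylsilyloxy)benzyl]-4-[hydroxy(4-methoxyphenyl)methyl]-1-methyl-1H-imidazol-2-yl}-N,N-dimethylformimidamide | CN(C)/C=N/c1nc(C(O)c2ccc(OC)cc2)c(Cc2cc(O[Si](C(C)C)(C(C)C)C(C)C)c(OC)c(OC)c2)n1C
F3 | step 5 | 2-[(E)-(dimethylaminomethylene)amino]-5-[4,5-dimethoxy-3-(triisopropylsilyloxy)benzyl]-1-methyl-1H-imidazol-4-yl diphenyl phosphate | CN(C)/C=N/c1nc(OP(=O)(Oc2ccccc2)Oc2ccccc2)c(Cc2cc(O[Si](C(C)C)(C(C)C)C(C)C)c(OC)c(OC)c2)n1C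
F4 | step 9 | ethyl 2-({5-[4,5-dimethoxy-3-(triisopropylsilyloxy)benzyl]-4-(4-methoxybenzyl)-1-methyl-1H-imidazol-2-yl}amino)-2-iminoacetate | CCOC(=O)C(=N)Nc1nc(Cc2ccc(OC)cc2)c(Cc2cc(O[Si](C(C)C)(C(C)C)C(C)C)c(OC)c(OC)c2)n1C
F5 | step 9 | ethyl 2-({5-[4,5-dimethoxy-3-(triisopropylsilyloxy)benzyl]-4-(4-methoxybenzyl)-1-methyl-1H-imidazol-2-yl}amino)-2-[(methylcarbamoyl)imino]acetate | CCOC(=O)C(=NC(=O)NC)Nc1nc(Cc2ccc(OC)cc2)c(Cc2cc(O[Si](C(C)C)(C(C)C)C(C)C)c(OC)c(OC)c2)n1C
F6 | step 8 | 5-{[2-amino-4-(4-methoxybenzyl)-1-methyl-1H-imidazol-5-yl]methyl}-2,3-dimethoxyphenol | COc1ccc(Cc2nc(N)n(C)c2Cc2cc(O)c(OC)c(OC)c2)cc1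
F7 | step 8 | 2-amino-5-[4,5-dimethoxy-3-(trimethylsilyloxy)benzyl]-4-(4-methoxybenzyl)-1-methyl-1H-imidazole | COc1ccc(Cc2nc(N)n(C)c2Cc2cc(O[Si](C)(C)C)c(OC)c(OC)c2)cc1
F8 | step 8 | 4-({5-[4,5-dimethoxy-3-(trimethylsilyloxy)benzyl]-4-(4-methoxybenzyl)-1-methyl-1H-imidazol-2-yl}amino)-1-methyl-1H-imidazole-2,5-dione | COc1ccc(Cc2nc(NC3=NC(=O)N(C)C3=O)n(C)c2Cc2cc(O[Si](C)(C)C)c(OC)c(OC)c2)cc1
A1 | alternative 1 | racemic N-[1-(3-benzyloxy-4,5-dimethoxyphenyl)but-3-yn-2-yl]-N-methyl-N'-tosylguanidine | C#CC(Cc1cc(OCc2ccccc2)c(OC)c(OC)c1)N(C)C(N)=NS(=O)(=O)c1ccc(C)cc1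
A2 | alternative 1 | 4-methoxyphenyl trifluoromethanesulfonate | COc1ccc(OS(=O)(=O)C(F)(F)F)cc1
A3 | alternative 1 | N-tosyl 2-amino-5-(3-benzyloxy-4,5-dimethoxybenzyl)-4-(4-methoxybenzyl)-1-methylimidazole | COc1ccc(Cc2nc(NS(=O)(=O)c3ccc(C)cc3)n(C)c2Cc2cc(OCc3ccccc3)c(OC)c(OC)c2)cc1
A4 | alternative 2 | 2-[bis(tert-butoxycarbonyl)amino]-5-iodo-4-(4-methoxybenzyl)-1-methylimidazole | COc1ccc(Cc2nc(N(C(=O)OC(C)(C)C)C(=O)OC(C)(C)C)n(C)c2I)cc1
A5 | alternative 2 | N-hydroxyphthalimide ester of (3-benzyloxy-4,5-dimethoxyphenyl)acetic acid | COc1cc(CC(=O)ON2C(=O)c3ccccc3C2=O)cc(OCc2ccccc2)c1OC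
A6 | alternative 2 | 2-[bis(tert-butoxycarbonyl)amino]-5-(3-benzyloxy-4,5-dimethoxybenzyl)-4-(4-methoxybenzyl)-1-methylimidazole | COc1ccc(Cc2nc(N(C(=O)OC(C)(C)C)C(=O)OC(C)(C)C)n(C)c2Cc2cc(OCc3ccccc3)c(OC)c(OC)c2)cc1
A7 | alternative 3 | 2-bromo-5-(3-benzyloxy-4,5-dimethoxybenzyl)-4-(4-methoxybenzyl)-1-methylimidazole | COc1ccc(Cc2nc(Br)n(C)c2Cc2cc(OCc3ccccc3)c(OC)c(OC)c2)cc1
A8 | alternative 3 | 4-amino-1-methyl-1H-imidazole-2,5-dione | CN1C(=O)N=C(N)C1=O
A9 | alternative 3 | O-benzyl ether of the target | COc1ccc(Cc2nc(NC3=NC(=O)N(C)C3=O)n(C)c2Cc2cc(OCc3ccccc3)c(OC)c(OC)c2)cc1
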